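**Plan** (atoms numbered as in bicyclo[3.3.1]nonane: C1 acyl bridgehead, C2 C=O, C3, C4 enol carbon, C5 bridgehead H, C6, C7 prenyl, C8 quaternary, C9 bridging C=O; ring A = C1–C5 + C9, ring B = C5–C9 + C1)
- Retrosynthetic cuts, in order: C1–isobutyryl (bridgehead acylation), C2=O (allylic oxidation), prenyl C=C (Wittig), C1–C8 (closes ring B), C5–C6 (alkylation), then the bond between C8 and the prenyl CH2 plus a lactone (cyclopropanation of farnesyl diazoacetate).
- Forward: farnesol gives a cyclopropane lactone (temporary ring); its C6 arm is joined to ring A, used as symmetric 1,5-dimethoxycyclohexa-1,4-diene with sp3 C5; ring B is closed last by C1 attacking C8 as the cyclopropane opens.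
- Enabling feature: C8 is fully alkyl-substituted and 1,3-related to the prenyl CH2 on C7, so C7, C8 and that CH2 can be tied up as a cyclopropane whose C8–CH2 bond is polarized by a formyl helper (later the prenyl CH=); ring A offers an enol ether carbon (C1) 1,3 to C5.
- Stereochemistry: Rh2(5R-MEPY)4 cyclopropanation of the E-olefin sets C7 and the precursor of C8; the key step inverts C8 and, through a chair transition state, uses one of two diastereotopic enol ethers, fixing C1 and C5; the bridgehead acylation retains configuration.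

Key step: step 10

Remark: 27 is written as the given C4-enol tautomer of the C2/C4 β-diketone, and diene 10 is taken as a purchasable compound (otherwise one Birch reduction of 1,3-dimethoxybenzene).

Step 1
Reactants: 1 (2E,6E)-farnesol; 2 bromoacetyl bromide
Product: 3 (2E,6E)-farnesyl bromoacetate
Conditions: NaHCO3, MeCN, 0 °C
Reagents that add atoms: none
Why: O-acylation of a primary allylic alcohol by an acid bromide; bicarbonate buffering should keep the acid-sensitive triene intact.

Step 2
Reactants: 3 (2E,6E)-farnesyl bromoacetate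
Product: 4 (2E,6E)-farnesyl diazoacetate
Conditions: TsNHNHTs, DBU, THF, 0 °C
Reagents that add atoms: N,N'-ditosylhydrazine, Cc1ccc(cc1)S(=O)(=O)NNS(=O)(=O)c1ccc(C)cc1
Why: N-alkylation of the bis-sulfonylhydrazine followed by two base-induced losses of sulfinate (Bamford–Stevens-type elimination) should give the diazoacetate without acid.

Step 3
Reactants: 4 (2E,6E)-farnesyl diazoacetate
Product: 5 (1R,5S,6R)-6-[(3E)-4,8-dimethylnona-3,7-dien-1-yl]-6-methyl-3-oxabicyclo[3.1.0]hexan-2-one (6-methyl syn to the lactone ring)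
Conditions: Rh2(5R-MEPY)4 (dirhodium tetrakis[methyl (5R)-2-oxopyrrolidine-5-carboxylate], 1 mol %), CH2Cl2, reflux, slow addition
Reagents that add atoms: none
Why: Intramolecular cyclopropanation of the allylic olefin by the rhodium carbenoid; the chiral carboxamidate catalyst selects the olefin face, which sets the future C7, and the E-geometry places the methyl syn to the lactone, which sets the carbon that becomes C8 after inversion.

Step 4
Reactants: 5 cyclopropane lactone
Product: 7 tert-butyldimethylsilyl ester of the ring-opened acid with the former lactone CH2O as CH2OSiMe2t-Bu (both arms cis to the ring methyl), via potassium carboxylate 6 (not isolated)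
Conditions: KOH, MeOH–H2O, 23 °C; evaporate, dry azeotropically; t-BuMe2SiCl, imidazole, DMAP (cat.), DMF, 0 → 23 °C
Reagents that add atoms: potassium hydroxide, [K+].[OH-]; tert-butyldimethylsilyl chloride, CC(C)(C)[Si](C)(C)Cl
Why: Saponification then exhaustive silylation opens the temporary ring while the two cyclopropane arms stay at different oxidation levels (the corresponding diol would be meso and the asymmetry of step 3 would be lost).

Step 5
Reactants: 7 silyl ester silyl ether
Product: 8 [(1R,2S,3S)-3-({[tert-butyl(dimethyl)silyl]oxy}methyl)-2-[(3E)-4,8-dimethylnona-3,7-dien-1-yl]-2-methylcyclopropyl]methanol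
Conditions: LiAlH4, Et2O, 0 °C
Reagents that add atoms: none
Why: Hydride reduction of the silyl ester to the primary alcohol (the future C6) while the primary silyl ether should persist.

Step 6
Reactants: 8 cyclopropylmethanol
Product: 9 bromide of 8 (CH2Br in place of CH2OH, configuration as in 8)
Conditions: CBr4, PPh3, imidazole, CH2Cl2, 0 °C; used at once
Reagents that add atoms: carbon tetrabromide, BrC(Br)(Br)Br
Why: Appel bromination by SN2 displacement of the alkoxyphosphonium; cold, buffered, non-ionizing conditions should hold back the cyclopropylcarbinyl-to-homoallyl rearrangement.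

Step 7
Reactants: 9 cyclopropylmethyl bromide; 10 1,5-dimethoxycyclohexa-1,4-diene
Product: 12 6-(cyclopropylmethyl)-1,5-dimethoxycyclohexa-1,4-diene carrying the CH2OSiMe2t-Bu arm (cyclopropane as in 8), via lithiated diene 11 (not isolated)
Conditions: 10, t-BuLi, THF, −78 °C; HMPA; then 9, −78 → −40 °C
Reagents that add atoms: none
Why: Deprotonation at the CH2 flanked by the two methoxy-bearing carbons and SN2 alkylation at that carbon form the C5–C6 bond; C5 becomes an sp3 CH with two identical enol ether arms, so no stereocentre arises.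

Step 8
Reactants: 12 silyl ether
Product: 13 primary alcohol of 12
Conditions: Bu4NF, THF, 0 °C
Reagents that add atoms: none
Why: Fluoride desilylation under basic conditions, which the acid-labile bis-enol ether should tolerate.

Step 9
Reactants: 13 alcohol
Product: 15 trans aldehyde (formyl trans to the CH2–ring A arm on the cyclopropane), via cis aldehyde 14 (not isolated)
Conditions: SO3·pyridine, DMSO, i-Pr2NEt, CH2Cl2, 0 °C; then DBU (0.2 equiv), 23 °C
Reagents that add atoms: none
Why: Parikh–Doering oxidation (non-acidic) followed by base epimerization through the aldehyde enolate, which should relieve the all-cis substitution and move the formyl carbon out of reach of ring A.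

Step 10
Reactants: 15 trans aldehyde
Product: 18 2-[4-methoxy-8-methyl-8-[(3E)-4,8-dimethylnona-3,7-dien-1-yl]-9-oxobicyclo[3.3.1]non-3-en-7-yl]acetaldehyde (C5, C7, C8 as in 27; C1 bears H), via oxocarbenium triflate 16 (not isolated), via keto enol silyl ether 17 (not isolated)
Conditions: Me3SiOTf (1.5 equiv), 2,6-di-tert-butyl-4-methylpyridine, Me2S (10 equiv), CH2Cl2 (0.005 M), −78 → −40 °C; aq NaHCO3; then K2CO3, MeOH, 0 °C
Reagents that add atoms: none
Why: Proposed new method: Me3SiOTf silylates the formyl oxygen of 15, which polarizes the cyclopropane bond between the formyl-bearing carbon and the fully alkyl-substituted C8, and the enol ether carbon C1 attacks C8 from the rear as that bond breaks with release of ring strain, giving C9 oxocarbenium 16 that Me2S should demethylate to ketone 17 before the new enol silyl ether can add to C9; the closest known reaction types are the Lewis acid-promoted homo-Michael opening of acceptor-substituted cyclopropanes by enol ethers with inversion and the Me3SiOTf-mediated epoxide-opening cyclization of 6-alkyl-1,5-dimethoxycyclohexa-1,4-dienes to bicyclo[3.3.1]nonanes. Ring B closes in a 6-exo-tet mode (the breaking cyclopropane bond lies outside the new ring) through a chair transition state. C8 is set by inversion of the cyclopropane carbon made in step 3, C7 is carried over unchanged, and C1 and C5 are set because only one of the two diastereotopic enol ethers of the symmetric ring A can reach the rear of C8 with the departing carbon anti and equatorial. The step needs attack at C8 and not at C7 or at the carbonyl carbon, which the tertiary character of C8, the trans placement of the formyl group and high dilution should secure.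

Step 11
Reactants: 18 keto aldehyde; 19 isopropyltriphenylphosphonium iodide
Product: 21 4-methoxy-8-methyl-8-[(3E)-4,8-dimethylnona-3,7-dien-1-yl]-7-(3-methylbut-2-en-1-yl)bicyclo[3.3.1]non-3-en-9-one (configuration as in 18), via phosphorus ylide 20 (not isolated)
Conditions: 19, n-BuLi, THF, 0 °C; then 18, −78 → 0 °C
Reagents that add atoms: none
Why: Wittig olefination turns the formyl helper into the prenyl group; the aldehyde should react far faster than the C9 ketone, which is flanked by two bridgeheads and cannot enolize.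

Step 12
Reactants: 21 prenyl ketone
Product: 22 4-methoxy-8-methyl-8-[(3E)-4,8-dimethylnona-3,7-dien-1-yl]-7-(3-methylbut-2-en-1-yl)bicyclo[3.3.1]non-3-ene-2,9-dione
Conditions: PhI(OAc)2, t-BuOOH, Cs2CO3, EtOAc, −20 °C
Reagents that add atoms: tert-butyl hydroperoxide, CC(C)(C)OO
Why: Radical allylic C–H oxidation: the tert-butylperoxy radical should abstract hydrogen preferentially from C2, whose radical is stabilized by the adjacent enol ether, and the resulting peroxide collapses to the C2 ketone (vinylogous ester).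

Step 13
Reactants: 22 vinylogous ester; 23 isobutyryl chloride
Product: 25 4-methoxy-1-(2-methylpropanoyl) derivative of 22 (C1, C5, C7, C8 as in 27), via bridgehead lithio compound 24 (not isolated)
Conditions: LiN(i-Pr)2, THF, −78 °C; then 23, −78 °C
Reagents that add atoms: none
Why: Bridgehead lithiation at C1, the α' position flanked by the C2 and C9 carbonyls, followed by C-acylation; the bicycle fixes the configuration, so the acyl group enters with retention.

Step 14
Reactants: 25 O-methyl derivative of the target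
Product: 27 (1R,5R,7S,8R)-4-hydroxy-8-methyl-8-[(3E)-4,8-dimethylnona-3,7-dien-1-yl]-7-(3-methylbut-2-en-1-yl)-1-(2-methylpropanoyl)bicyclo[3.3.1]non-3-ene-2,9-dione, via lithium enolate 26 (not isolated)
Conditions: LiCl, DMSO, 120 °C; then aq HCl (pH 3)
Reagents that add atoms: none
Why: SN2 O-demethylation of the vinylogous methyl ester by chloride (Krapcho-type dealkylation) under non-acidic conditions that should spare the prenyl groups and the bridgehead triketone.

**Compound list**
1 | (2E,6E)-farnesol | CC(C)=CCC/C(C)=C/CC/C(C)=C/CO | starting material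
2 | bromoacetyl bromide | BrCC(Br)=O | starting material
3 | (2E,6E)-farnesyl bromoacetate | CC(C)=CCC/C(C)=C/CC/C(C)=C/COC(=O)CBr | intermediate
4 | (2E,6E)-farnesyl diazoacetate | CC(C)=CCC/C(C)=C/CC/C(C)=C/COC(=O)C=[N+]=[N-] | intermediate
5 | (1R,5S,6R)-6-[(3E)-4,8-dimethylnona-3,7-dien-1-yl]-6-methyl-3-oxabicyclo[3.1.0]hexan-2-one | O=C1OC[C@H]2[C@@H]1[C@]2(C)CC/C=C(C)/CCC=C(C)C | intermediate
6 | potassium salt of the ring-opened cis hydroxy acid of 5 | OC[C@H]1[C@@H](C(=O)[O-])[C@]1(C)CC/C=C(C)/CCC=C(C)C.[K+] | intermediate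
7 | tert-butyldimethylsilyl ester of the acid with cis CH2OSiMe2t-Bu arm | CC(C)(C)[Si](C)(C)OC[C@H]1[C@@H](C(=O)O[Si](C)(C)C(C)(C)C)[C@]1(C)CC/C=C(C)/CCC=C(C)C | intermediate
8 | [(1R,2S,3S)-3-({[tert-butyl(dimethyl)silyl]oxy}methyl)-2-[(3E)-4,8-dimethylnona-3,7-dien-1-yl]-2-methylcyclopropyl]methanol | CC(C)(C)[Si](C)(C)OC[C@H]1[C@@H](CO)[C@]1(C)CC/C=C(C)/CCC=C(C)C | intermediate
9 | bromide of 8 (CH2Br in place of CH2OH) | CC(C)(C)[Si](C)(C)OC[C@H]1[C@@H](CBr)[C@]1(C)CC/C=C(C)/CCC=C(C)C | intermediate
10 | 1,5-dimethoxycyclohexa-1,4-diene | COC1=CCC=C(OC)C1 | starting material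
11 | 6-lithio-1,5-dimethoxycyclohexa-1,4-diene | COC1=CCC=C(OC)C1[Li] | intermediate
12 | 6-(cyclopropylmethyl)-1,5-dimethoxycyclohexa-1,4-diene with CH2OSiMe2t-Bu arm (cyclopropane as in 8) | CC(C)(C)[Si](C)(C)OC[C@H]1[C@@H](CC2C(OC)=CCC=C2OC)[C@]1(C)CC/C=C(C)/CCC=C(C)C | intermediate
13 | primary alcohol from 12 | OC[C@H]1[C@@H](CC2C(OC)=CCC=C2OC)[C@]1(C)CC/C=C(C)/CCC=C(C)C | intermediate
14 | cis aldehyde (formyl cis to the CH2–ring A arm) | O=C[C@H]1[C@@H](CC2C(OC)=CCC=C2OC)[C@]1(C)CC/C=C(C)/CCC=C(C)C | intermediate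
15 | trans aldehyde (formyl trans to the CH2–ring A arm) | O=C[C@@H]1[C@@H](CC2C(OC)=CCC=C2OC)[C@]1(C)CC/C=C(C)/CCC=C(C)C | intermediate
16 | bicyclic C9 O-methyl oxocarbenium triflate with enol silyl ether side chain | CC(C)=CCC/C(C)=C/CC[C@]1(C)[C@@H](C=CO[Si](C)(C)C)C[C@H]2C(=[O+]C)[C@@H]1CC=C2OC.[O-]S(=O)(=O)C(F)(F)F | intermediate
17 | bicyclic C9 ketone with enol silyl ether side chain | CC(C)=CCC/C(C)=C/CC[C@]1(C)[C@@H](C=CO[Si](C)(C)C)C[C@H]2C(=O)[C@@H]1CC=C2OC | intermediate
18 | 2-[4-methoxy-8-methyl-8-[(3E)-4,8-dimethylnona-3,7-dien-1-yl]-9-oxobicyclo[3.3.1]non-3-en-7-yl]acetaldehyde (C5, C7, C8 as in 27) | CC(C)=CCC/C(C)=C/CC[C@]1(C)[C@@H](CC=O)C[C@H]2C(=O)[C@@H]1CC=C2OC | intermediate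
19 | isopropyltriphenylphosphonium iodide | CC(C)[P+](c1ccccc1)(c1ccccc1)c1ccccc1.[I-] | starting material
20 | isopropylidenetriphenylphosphorane | CC(C)=P(c1ccccc1)(c1ccccc1)c1ccccc1 | intermediate
21 | 4-methoxy-8-methyl-8-[(3E)-4,8-dimethylnona-3,7-dien-1-yl]-7-(3-methylbut-2-en-1-yl)bicyclo[3.3.1]non-3-en-9-one | CC(C)=CCC/C(C)=C/CC[C@]1(C)[C@@H](CC=C(C)C)C[C@H]2C(=O)[C@@H]1CC=C2OC | intermediate
22 | 4-methoxy-8-methyl-8-[(3E)-4,8-dimethylnona-3,7-dien-1-yl]-7-(3-methylbut-2-en-1-yl)bicyclo[3.3.1]non-3-ene-2,9-dione | CC(C)=CCC/C(C)=C/CC[C@]1(C)[C@@H](CC=C(C)C)C[C@H]2C(=O)[C@@H]1C(=O)C=C2OC | intermediate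
23 | isobutyryl chloride | CC(C)C(Cl)=O | starting material
24 | C1-lithio derivative of 22 | CC(C)=CCC/C(C)=C/CC[C@]1(C)[C@@H](CC=C(C)C)C[C@H]2C(=O)[C@]1([Li])C(=O)C=C2OC | intermediate
25 | O-methyl derivative of the target | CC(C)=CCC/C(C)=C/CC[C@]1(C)[C@@H](CC=C(C)C)C[C@H]2C(=O)[C@]1(C(=O)C(C)C)C(=O)C=C2OC | intermediate
26 | lithium enolate of the target | CC(C)=CCC/C(C)=C/CC[C@]1(C)[C@@H](CC=C(C)C)C[C@H]2C(=O)[C@]1(C(=O)C(C)C)C(=O)C=C2[O-].[Li+] | intermediate
27 | (1R,5R,7S,8R)-4-hydroxy-8-methyl-8-[(3E)-4,8-dimethylnona-3,7-dien-1-yl]-7-(3-methylbut-2-en-1-yl)-1-(2-methylpropanoyl)bicyclo[3.3.1]non-3-ene-2,9-dione | CC(C)=CCC/C(C)=C/CC[C@]1(C)[C@@H](CC=C(C)C)C[C@H]2C(=O)[C@]1(C(=O)C(C)C)C(=O)C=C2O | target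

**Totals:** 14 steps; longest linear sequence 14 steps (from 1).

**Steps most likely to fail**

1. Step 10 (proposed new method). The enol ether may add to the silylated formyl group, or the freshly formed enol silyl ether may collapse onto the C9 oxocarbenium (formal (3+2) closure) before demethylation. Full ionization to a free C8 cation would also erode the stereospecificity. The fallback uses known chemistry, sets out from 1 and 11 and comes back at 22. Sharpless asymmetric epoxidation of 1 (Ti(Oi-Pr)4, L-(+)-diethyl tartrate, t-BuOOH) should give (2S,3S)-2,3-epoxyfarnesol F1. CBr4/PPh3 converts it into epoxy bromide F2, which alkylates lithiated diene 11 to epoxy diene F3. Me3SiOTf/2,6-lutidine then effects the epoxide-opening cyclization (inversion at the tertiary epoxide carbon, the future C8) to bicyclic methyl ketal F4 with a C7–O–C9 bridge. Allylic oxidation as in step 12 gives vinylogous ester F5, and Me2BBr opens the ketal to hydroxy diketone F6. PhOC(S)Cl/pyridine gives thionocarbonate F7, and Keck radical allylation (allyltributylstannane, AIBN) from the exo face should give 7-allyl compound F8. Cross-metathesis with 2-methyl-2-butene (second-generation Hoveyda–Grubbs catalyst) then gives 22.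

2. Step 12. Hydrogen abstraction may also occur at the allylic positions of the three trisubstituted olefins, or the allyl radical may be trapped at its methoxy-bearing end. The fallback sets out from 21 and comes back at 22. Aqueous oxalic acid/THF hydrolyses the enol ether to diketone F9. Pd(O2CCF3)2/DMSO/O2 dehydrogenation (C3 is the only enolizable side of the C4 ketone) gives enone F10. Tsuji–Wacker oxidation (Na2PdCl4, t-BuOOH, AcOH–H2O) gives β-diketone F11. Me3SiCHN2 then gives 22 together with its regioisomer F12, which is hydrolysed back to F11 and recycled.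

3. Step 13. Metalation may occur at C3 or C5 instead of C1, or the amide base may cleave the acylated product by a retro-Claisen path. The fallback sets out from 22 and comes back at 25. Lithium 2,2,6,6-tetramethylpiperidide added to 22 and Me3SiCl (in situ quench) blocks C3 as silyl compound F13. LiN(i-Pr)2 then isobutyraldehyde gives bridgehead carbinol F14, Dess–Martin periodinane oxidizes it to ketone F15, and Bu4NF removes the silyl group to give 25.

**Further compounds**
F1 | step 10 | (2S,3S)-2,3-epoxyfarnesol | OC[C@@H]1O[C@@]1(C)CC/C=C(C)/CCC=C(C)C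
F2 | step 10 | epoxy bromide from F1 | BrC[C@@H]1O[C@@]1(C)CC/C=C(C)/CCC=C(C)C
F3 | step 10 | 6-(epoxyfarnesyl)-1,5-dimethoxycyclohexa-1,4-diene | COC1=CCC=C(OC)C1C[C@@H]1O[C@@]1(C)CC/C=C(C)/CCC=C(C)C
F4 | step 10 | bicyclic methyl ketal with C7–O–C9 bridge | CC(C)=CCC/C(C)=C/CC[C@]1(C)[C@@H]2C[C@@H]3C(OC)=CC[C@H]1[C@]3(OC)O2
F5 | step 10 | C2-oxo vinylogous ester of F4 | CC(C)=CCC/C(C)=C/CC[C@]1(C)[C@@H]2C[C@@H]3C(OC)=CC(=O)[C@H]1[C@]3(OC)O2
F6 | step 10 | 7-hydroxy-4-methoxy-bicyclo[3.3.1]non-3-ene-2,9-dione (side chains as in 22 without prenyl) | CC(C)=CCC/C(C)=C/CC[C@]1(C)[C@@H](O)C[C@H]2C(=O)[C@@H]1C(=O)C=C2OC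
F7 | step 10 | O-phenyl thionocarbonate of F6 | CC(C)=CCC/C(C)=C/CC[C@]1(C)[C@@H](OC(=S)Oc3ccccc3)C[C@H]2C(=O)[C@@H]1C(=O)C=C2OC
F8 | step 10 | 7-allyl analogue of 22 | CC(C)=CCC/C(C)=C/CC[C@]1(C)[C@@H](CC=C)C[C@H]2C(=O)[C@@H]1C(=O)C=C2OC
F9 | step 12 | 4,9-diketone from hydrolysis of 21 | CC(C)=CCC/C(C)=C/CC[C@]1(C)[C@@H](CC=C(C)C)C[C@H]2C(=O)[C@@H]1CCC2=O
F10 | step 12 | 2-ene-4,9-dione | CC(C)=CCC/C(C)=C/CC[C@]1(C)[C@@H](CC=C(C)C)C[C@H]2C(=O)[C@@H]1C=CC2=O
F11 | step 12 | 2,4,9-trione (enol form, no C1 acyl) | CC(C)=CCC/C(C)=C/CC[C@]1(C)[C@@H](CC=C(C)C)C[C@H]2C(=O)[C@@H]1C(=O)C=C2O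
F12 | step 12 | 2-methoxy regioisomer of 22 | CC(C)=CCC/C(C)=C/CC[C@]1(C)[C@@H](CC=C(C)C)C[C@H]2C(=O)[C@@H]1C(OC)=CC2=O
F13 | step 13 | 3-trimethylsilyl derivative of 22 | CC(C)=CCC/C(C)=C/CC[C@]1(C)[C@@H](CC=C(C)C)C[C@H]2C(=O)[C@@H]1C(=O)C([Si](C)(C)C)=C2OC
F14 | step 13 | C1 (1-hydroxy-2-methylpropyl) carbinol of F13 (carbinol centre either way) | CC(C)=CCC/C(C)=C/CC[C@]1(C)[C@@H](CC=C(C)C)C[C@H]2C(=O)[C@]1(C(O)C(C)C)C(=O)C([Si](C)(C)C)=C2OC
F15 | step 13 | 3-trimethylsilyl derivative of 25 | CC(C)=CCC/C(C)=C/CC[C@]1(C)[C@@H](CC=C(C)C)C[C@H]2C(=O)[C@]1(C(=O)C(C)C)C(=O)C([Si](C)(C)C)=C2OC
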